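Numbering (spirovetivane): ring A = C1–C5 (C2 isopropenyl, C4 O-isobutyryl); ring B = C5–C10 (C6 Me, C6=C7, C8=O, C9 OAc, C10 Me); C5 is the spiro atom.
Cuts: first the two ester C–O bonds, the C6=C7 unsaturation, C9–O, C10–H, C6–CH3 and C10–CH3, which leaves hydroxy ketone 10. Then C5–C6 (C6 goes back to C10), C6=C7 (metathesis), C6–C10 (vinyl addition), C8–C9 (allylation) and C4=C5 (aldol).
Enabling feature: in 10 the unit O–C4–C5–C10=O is a β-hydroxy ketone whose quaternary α-carbon is the spiro atom, with C6 anti to the C4 oxygen across ring A. This is the product pattern of a 2,3-epoxy alcohol semipinacol shift, so ring B is grown from a five-membered carbinol ring (C6–C10) standing on a C4–C5 oxirane, a helper ring that the target lacks.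
Forward order: ring A (from limonene), oxirane, five-membered carbinol ring, enlargement to ring B, then C10 methyl, C8 ketone, C6 methyl, C10–H, C9–O, C6=C7, acetate.
Stereochemistry: C2 comes from (S)-limonene, C4 from epoxidation anti to the isopropenyl group, and C5 from the anti 1,2-shift. C10 comes from hydride delivery to the ring-B face opposite C4, and C9 from oxidation anti to the C10 methyl.

Key step: step 7

Assumption: stereocentres that are erased later (the new centres of 2, the carbinol carbon of 8 and 9, C6 of 16 to 20) are left open in the SMILES, and both epimers are carried on together.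

Step 1
Reactants: 1 (S)-(−)-limonene
Product: 3 (3S)-3-(prop-1-en-2-yl)-6-oxoheptanal, via limonene 1,2-ozonide 2 (not isolated)
Conditions: O3 (1.0 equiv, metered), CH2Cl2, −78 °C; then Me2S, −78 °C to rt
Reagents that add atoms: ozone, [O-][O+]=O
Why: Chemoselective ozonolysis, in which the electron-richer trisubstituted ring alkene should be cleaved before the 1,1-disubstituted isopropenyl group and the future C2 centre is not touched.

Step 2
Reactants: 3 (3S)-3-(prop-1-en-2-yl)-6-oxoheptanal
Product: 4 1-[(4R)-4-(prop-1-en-2-yl)cyclopent-1-en-1-yl]ethan-1-one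
Conditions: KOH (cat.), H2O/MeOH, rt
Reagents that add atoms: none
Why: Intramolecular aldol condensation under thermodynamic hydroxide conditions, in which the ketone-side enolate carbon (C5) adds to the aldehyde (C4) in a 5-enolexo closure and loses water to the conjugated acetylcyclopentene, with C2 remote from any acidic position.

Step 3
Reactants: 4 1-[(4R)-4-(prop-1-en-2-yl)cyclopent-1-en-1-yl]ethan-1-one
Product: 6 1-[(4R)-4-(prop-1-en-2-yl)cyclopent-1-en-1-yl]pent-4-en-1-one, via lithium enolate 5 (not isolated)
Conditions: LiN(i-Pr)2, THF, −78 °C; then allyl bromide, DMPU, −78 to −20 °C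
Reagents that add atoms: allyl bromide, C=CCBr
Why: Kinetic α'-deprotonation of the methyl ketone followed by SN2 enolate alkylation joins C9 to C8 and brings in C7 with a sacrificial CH2.

Step 4
Reactants: 6 1-[(4R)-4-(prop-1-en-2-yl)cyclopent-1-en-1-yl]pent-4-en-1-one
Product: 7 1-[3-(prop-1-en-2-yl)-6-oxabicyclo[3.1.0]hexan-1-yl]pent-4-en-1-one (oxirane oxygen anti to the isopropenyl group)
Conditions: 30% H2O2, NaOH (cat.), MeOH, 0 °C
Reagents that add atoms: hydrogen peroxide, OO
Why: Weitz–Scheffer nucleophilic epoxidation touches only the enone alkene, and hydroperoxide should add to C4 on the ring-A face anti to the C2 isopropenyl group, which sets the C4–O configuration and the temporary C5–O bond.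

Step 5
Reactants: 7 epoxy ketone
Product: 8 3-[3-(prop-1-en-2-yl)-6-oxabicyclo[3.1.0]hexan-1-yl]hepta-1,6-dien-3-ol (carbinol centre open)
Conditions: CH2=CHMgBr, THF, −78 °C; then H2O
Reagents that add atoms: vinylmagnesium bromide, C=C[Mg]Br
Why: Grignard 1,2-addition to an α,β-epoxy ketone is faster than oxirane opening at low temperature and attaches C6 to C10; the new carbinol centre is lost in step 7 and needs no control.

Step 6
Reactants: 8 divinyl-type carbinol
Product: 9 1-[3-(prop-1-en-2-yl)-6-oxabicyclo[3.1.0]hexan-1-yl]cyclopent-2-en-1-ol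
Conditions: second-generation Grubbs catalyst (2 mol %), CH2Cl2, 40 °C
Reagents that add atoms: none
Why: Ring-closing metathesis of the two monosubstituted alkenes of a 1,6-diene closes the five-membered carbinol ring (C6–C10), while the 1,1-disubstituted isopropenyl group and the oxirane stay inert.

Step 7
Reactants: 9 1-[3-(prop-1-en-2-yl)-6-oxabicyclo[3.1.0]hexan-1-yl]cyclopent-2-en-1-ol
Product: 11 10-oxo-2-(prop-1-en-2-yl)spiro[4.5]dec-6-en-4-yl 2-methylpropanoate (C4–O anti to isopropenyl and to C6 and syn to C10), via hydroxy ketone 10 (not isolated)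
Conditions: ZnBr2 (20 mol %), CH2Cl2, 0 °C to rt; then pyridine, DMAP, i-PrCOCl, 0 °C to rt
Reagents that add atoms: isobutyryl chloride, CC(C)C(=O)Cl
Why: ZnBr2 binds the oxirane oxygen, the tertiary C5–O bond lengthens and the alkenyl carbon C6 moves from C10 to C5 antiperiplanar to it while the carbinol becomes the C10 ketone; this is a semipinacol rearrangement of a 2,3-epoxy alcohol in its ring-enlarging form, known for 1-(epoxycycloalkyl)cycloalkanols. No ring is closed by cyclisation: C5 is inserted into the C6–C10 bond, so the five-membered carbinol ring becomes six-membered ring B, and the oxirane, a helper ring absent from the target, is opened. C5 forms with inversion, which puts C6 anti and C10 syn to the oxygen that stays on C4 with its configuration, so the oxirane face chosen in step 4 controls both centres and the epimers at the carbinol carbon of 9 converge. The step needs cleavage of the tertiary rather than the secondary C–O bond, secured by the better cation stabilisation at C5, and migration of C6 rather than C9, secured by the higher migratory aptitude of an sp2 carbon whose π bond can bridge to C5. The mild catalytic Lewis acid should spare the isopropenyl group, and acylation in the same flask removes the β-hydroxy ketone before retro-aldol opening of ring A can start and installs the final C4 ester.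

Step 8
Reactants: 11 keto ester
Product: 13 10-(trifluoromethylsulfonyloxy)-2-(prop-1-en-2-yl)spiro[4.5]deca-6,9-dien-4-yl 2-methylpropanoate, via potassium enolate 12 (not isolated)
Conditions: KN(SiMe3)2, THF, −78 °C; then N-(5-chloropyridin-2-yl)bis(trifluoromethanesulfonimide), −78 °C
Reagents that add atoms: N-(5-chloropyridin-2-yl)bis(trifluoromethanesulfonimide), O=S(=O)(N(c1ccc(Cl)cn1)S(=O)(=O)C(F)(F)F)C(F)(F)F
Why: Enol triflate formation, in which enolisation can only go towards C9 because C5 is quaternary and the ketone is more acidic than the hindered isobutyrate.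

Step 9
Reactants: 13 enol triflate
Product: 14 10-methyl-2-(prop-1-en-2-yl)spiro[4.5]deca-6,9-dien-4-yl 2-methylpropanoate
Conditions: MeMgBr, Fe(acac)3 (5 mol %), THF/NMP, −30 °C
Reagents that add atoms: methylmagnesium bromide, C[Mg]Br
Why: Iron-catalysed Kumada-type cross-coupling of alkenyl triflates is faster than Grignard attack on an ester at this temperature and places the C10 methyl group on a defined C9=C10 bond.

Step 10
Reactants: 14 skipped diene
Product: 15 10-methyl-8-oxo-2-(prop-1-en-2-yl)spiro[4.5]deca-6,9-dien-4-yl 2-methylpropanoate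
Conditions: dirhodium tetrakis(caprolactamate) Rh2(cap)4 (1 mol %), t-BuOOH (70% aq), K2CO3 (0.5 equiv), CH2Cl2, rt
Reagents that add atoms: tert-butyl hydroperoxide, CC(C)(C)OO
Why: Allylic C–H oxidation picks the doubly allylic and therefore weakest C8–H bonds, the quaternary C5 blocks aromatisation, and the conversion of 3,3-disubstituted cyclohexa-1,4-dienes into 4,4-disubstituted cyclohexadienones with hydroperoxide and a metal is a known reaction class.

Step 11
Reactants: 15 cross-conjugated dienone
Product: 16 6,10-dimethyl-8-oxo-2-(prop-1-en-2-yl)spiro[4.5]dec-9-en-4-yl 2-methylpropanoate (C6 open)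
Conditions: Me2CuLi (from MeLi and CuI), Et2O, −78 °C; then H2O
Reagents that add atoms: lithium dimethylcuprate, [Li+].C[Cu-]C
Why: Gilman conjugate addition is chemoselective for the β-monosubstituted terminus C6 over the β,β-disubstituted C10, so only one enone alkene (C9=C10) is left for step 12, and the new C6 centre is erased in step 14.

Step 12
Reactants: 16 enone
Product: 17 8-[dimethyl(phenyl)silyloxy]-6,10-dimethyl-2-(prop-1-en-2-yl)spiro[4.5]dec-8-en-4-yl 2-methylpropanoate (C10 methyl syn to C4)
Conditions: [(Ph3P)CuH]6 (5 mol % Cu), PhMe2SiH, toluene, rt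
Reagents that add atoms: dimethylphenylsilane, C[SiH](C)c1ccccc1
Why: Copper hydride-catalysed 1,4-hydrosilylation leaves isolated alkenes and esters alone and is known for β,β-disubstituted enones next to a quaternary carbon; hydride should reach C10 from the ring-B face that carries C1, because the other face is covered by C4 and its isobutyrate leaning over C10, which pushes the methyl group syn to C4 and gives a regiodefined C8=C9 enol ether.

Step 13
Reactants: 17 silyl enol ether
Product: 19 9-[dimethyl(phenyl)silyloxy]-6,10-dimethyl-8-oxo-2-(prop-1-en-2-yl)spiro[4.5]decan-4-yl 2-methylpropanoate (C9–O trans to C10 methyl), via silyloxy oxirane 18 (not isolated)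
Conditions: mCPBA (1.05 equiv), CH2Cl2, −20 °C
Reagents that add atoms: 3-chloroperbenzoic acid, O=C(OO)c1cccc(Cl)c1
Why: Rubottom oxidation, in which the peracid attacks the electron-rich enol ether well before the isopropenyl group and from the face anti to the C10 methyl group and C4, and the silyl shift then gives the α-silyloxy ketone with C9–O trans to the methyl group.

Step 14
Reactants: 19 α-silyloxy ketone
Product: 21 9-[dimethyl(phenyl)silyloxy]-6,10-dimethyl-8-oxo-2-(prop-1-en-2-yl)spiro[4.5]dec-6-en-4-yl 2-methylpropanoate, via lithium enolate 20 (not isolated)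
Conditions: LiN(SiMe3)2 (1.1 equiv), THF, −78 °C; then PhS(Cl)=N-t-Bu, −78 °C
Reagents that add atoms: none
Why: Mukaiyama dehydrogenation, in which kinetic deprotonation of an α-silyloxy ketone goes to the free CH2 (C7), sulfur transfer and syn elimination with the C6–H then give the C6=C7 enone, and the uncontrolled C6 centre disappears.

Step 15
Reactants: 21 α'-silyloxy enone
Product: 23 (2S,4R,5R,9R,10S)-9-acetoxy-6,10-dimethyl-8-oxo-2-(prop-1-en-2-yl)spiro[4.5]dec-6-en-4-yl 2-methylpropanoate, via hydroxy enone 22 (not isolated)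
Conditions: Et3N·3HF, MeCN, 0 °C; then Ac2O, pyridine, DMAP, rt
Reagents that add atoms: acetic anhydride, CC(=O)OC(C)=O
Why: Fluoride desilylation and DMAP-catalysed acetylation are mild enough to keep C9, whose trans arrangement to the C10 methyl group is also expected to be the more stable one.

Compound list
1 | (S)-(−)-limonene | CC1=CC[C@H](CC1)C(C)=C | starting material
2 | limonene 1,2-ozonide | CC12CC[C@H](C(C)=C)CC(OO1)O2 | intermediate
3 | (3S)-3-(prop-1-en-2-yl)-6-oxoheptanal | CC(=O)CC[C@@H](CC=O)C(C)=C | intermediate
4 | 1-[(4R)-4-(prop-1-en-2-yl)cyclopent-1-en-1-yl]ethan-1-one | CC(=O)C1=CC[C@H](C1)C(C)=C | intermediate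
5 | lithium enolate of 4 | C=C(O[Li])C1=CC[C@H](C1)C(C)=C | intermediate
6 | 1-[(4R)-4-(prop-1-en-2-yl)cyclopent-1-en-1-yl]pent-4-en-1-one | C=CCCC(=O)C1=CC[C@H](C1)C(C)=C | intermediate
7 | epoxy ketone, oxirane anti to isopropenyl | C=CCCC(=O)[C@]12C[C@H](C(C)=C)C[C@H]1O2 | intermediate
8 | epoxy hepta-1,6-dien-3-ol | C=CCCC(O)(C=C)[C@]12C[C@H](C(C)=C)C[C@H]1O2 | intermediate
9 | epoxy cyclopent-2-en-1-ol | OC3(C=CCC3)[C@]12C[C@H](C(C)=C)C[C@H]1O2 | intermediate
10 | 4-hydroxy-2-(prop-1-en-2-yl)spiro[4.5]dec-6-en-10-one | C=C(C)[C@@H]1C[C@@H](O)[C@@]2(C1)C=CCCC2=O | intermediate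
11 | isobutyrate of 10 | C=C(C)[C@@H]1C[C@@H](OC(=O)C(C)C)[C@@]2(C1)C=CCCC2=O | intermediate
12 | potassium enolate of 11 | C=C(C)[C@@H]1C[C@@H](OC(=O)C(C)C)[C@@]2(C1)C=CCC=C2O[K] | intermediate
13 | C10 enol triflate | C=C(C)[C@@H]1C[C@@H](OC(=O)C(C)C)[C@@]2(C1)C=CCC=C2OS(=O)(=O)C(F)(F)F | intermediate
14 | 10-methyl-6,9-diene | C=C(C)[C@@H]1C[C@@H](OC(=O)C(C)C)[C@@]2(C1)C=CCC=C2C | intermediate
15 | 10-methyl-6,9-dien-8-one | C=C(C)[C@@H]1C[C@@H](OC(=O)C(C)C)[C@@]2(C1)C=CC(=O)C=C2C | intermediate
16 | 6,10-dimethyl-9-en-8-one | C=C(C)[C@@H]1C[C@@H](OC(=O)C(C)C)[C@@]2(C1)C(C)CC(=O)C=C2C | intermediate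
17 | C8=C9 dimethylphenylsilyl enol ether | C=C(C)[C@@H]1C[C@@H](OC(=O)C(C)C)[C@@]2(C1)C(C)CC(O[Si](C)(C)c3ccccc3)=C[C@H]2C | intermediate
18 | silyloxy oxirane | C=C(C)[C@@H]1C[C@@H](OC(=O)C(C)C)[C@@]2(C1)C(C)C[C@]3(O[Si](C)(C)c4ccccc4)O[C@@H]3[C@H]2C | intermediate
19 | 9-silyloxy-8-ketone | C=C(C)[C@@H]1C[C@@H](OC(=O)C(C)C)[C@@]2(C1)C(C)CC(=O)[C@H](O[Si](C)(C)c3ccccc3)[C@H]2C | intermediate
20 | lithium C7=C8 enolate of 19 | C=C(C)[C@@H]1C[C@@H](OC(=O)C(C)C)[C@@]2(C1)C(C)C=C(O[Li])[C@H](O[Si](C)(C)c3ccccc3)[C@H]2C | intermediate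
21 | 9-silyloxy-6-en-8-one | C=C(C)[C@@H]1C[C@@H](OC(=O)C(C)C)[C@@]2(C1)C(C)=CC(=O)[C@H](O[Si](C)(C)c3ccccc3)[C@H]2C | intermediate
22 | 9-hydroxy-6-en-8-one | C=C(C)[C@@H]1C[C@@H](OC(=O)C(C)C)[C@@]2(C1)C(C)=CC(=O)[C@H](O)[C@H]2C | intermediate
23 | CNP0229299.1 | C=C(C)[C@@H]1C[C@@H](OC(=O)C(C)C)[C@@]2(C1)C(C)=CC(=O)[C@H](OC(C)=O)[C@H]2C | target

Total step count: 15. Longest linear sequence: 15 steps (fully linear from 1).

Steps most likely to fail

Step 7. The Lewis acid may ionise the tertiary allylic carbinol instead of opening the oxirane. The sp3 carbon C9 or the C4 hydrogen may migrate in place of C6, or ring A may open by retro-aldol cleavage before acylation. The fallback sets out from 8 and comes back at 11, and it gives up the enlargement while keeping the stereochemical logic. The same shift is run on the open-chain carbinol 8, where the vinyl group turns freely into the antiperiplanar position and ionisation gives a less stabilised cation. This leads to the open-chain hydroxy ketone F1. Acylation with isobutyryl chloride gives the open-chain keto ester F2. Ring-closing metathesis of the C5 vinyl group with the pentenoyl chain then closes ring B directly to 11.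

Step 12. Hydride transfer to C10 may be too slow next to the quaternary C5, 1,2-reduction may compete, or delivery may come from the wrong face if the C6 methyl group sits on the open face. The fallback sets out from 16 and comes back at 22. It replaces the bulky copper hydride cluster with a rhodium silyl hydride that binds the carbonyl oxygen first (1,4-hydrosilylation with RhCl(PPh3)3 and Et3SiH), which gives the triethylsilyl enol ether F3. Rubottom oxidation gives the triethylsilyloxy ketone F4. Dehydrogenation as in step 14 gives the triethylsilyloxy enone F5, and fluoride releases 22.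

Step 14. Deprotonation may occur at C9 or at the isobutyrate, the silyl group may wander, or the syn elimination may stall for the C6 epimer whose hydrogen cannot align. The fallback sets out from 15 and comes back at 21, and it fixes the site of unsaturation at the cuprate stage instead of by a later enolisation. The enolate from Me2CuLi addition to 15 is trapped with PhSeBr to give the C7 phenylselenyl enone F6. Copper hydride hydrosilylation gives the selenyl silyl enol ether F7. Two equivalents of mCPBA then oxidise the enol ether and the selenide together, and selenoxide syn elimination towards C6–H gives 21.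

Further compounds
F1 | step 7 | open-chain hydroxy ketone, 1-[2-hydroxy-4-(prop-1-en-2-yl)-1-vinylcyclopentyl]pent-4-en-1-one | C=C(C)[C@@H]1C[C@@H](O)[C@@](C1)(C=C)C(=O)CCC=C
F2 | step 7 | open-chain keto ester, isobutyrate of F1 | C=C(C)[C@@H]1C[C@@H](OC(=O)C(C)C)[C@@](C1)(C=C)C(=O)CCC=C
F3 | step 12 | triethylsilyl enol ether | C=C(C)[C@@H]1C[C@@H](OC(=O)C(C)C)[C@@]2(C1)C(C)CC(O[Si](CC)(CC)CC)=C[C@H]2C
F4 | step 12 | triethylsilyloxy ketone | C=C(C)[C@@H]1C[C@@H](OC(=O)C(C)C)[C@@]2(C1)C(C)CC(=O)[C@H](O[Si](CC)(CC)CC)[C@H]2C
F5 | step 12 | triethylsilyloxy enone | C=C(C)[C@@H]1C[C@@H](OC(=O)C(C)C)[C@@]2(C1)C(C)=CC(=O)[C@H](O[Si](CC)(CC)CC)[C@H]2C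
F6 | step 14 | C7 phenylselenyl enone | C=C(C)[C@@H]1C[C@@H](OC(=O)C(C)C)[C@@]2(C1)C(C)C([Se]c3ccccc3)C(=O)C=C2C
F7 | step 14 | selenyl silyl enol ether | C=C(C)[C@@H]1C[C@@H](OC(=O)C(C)C)[C@@]2(C1)C(C)C([Se]c3ccccc3)C(O[Si](C)(C)c3ccccc3)=C[C@H]2C
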